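At early times the starting material leaves with the summed forward rate constant of its steps, kA = 0.496 h⁻¹, faster than the target passes on to the isomer of the product B at 0.14 h⁻¹, so the target climbs first.

| flask | starting material | time |
|---|---|---|
| Thursday's | 1.1 M | 5.0 h |
| Tuesday's | 1.1 M | 10 h |
| Saturday's | 1.1 M | 20 h |

    starting material ⇌ target (K1 = 13, k1 = 0.38 h⁻¹)
    starting material ⇌ isomer of the product A (K2 = 4.5, k2 = 0.020 h⁻¹)
    starting material ⇌ third isomer (K3 = 2.3, k3 = 0.019 h⁻¹)
    starting material ⇌ dormant form (K4 = 0.38, k4 = 0.077 h⁻¹)
    target ⇌ isomer of the product B (K5 = 2.9, k5 = 0.14 h⁻¹)

- which of the two there is more of at the end, Thursday's (target / isomer of the product B)
- which of the two there is more of at the end, Tuesday's (target / isomer of the product B)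
- which of the two there is more of at the end, Saturday's (target / isomer of the product B)
- how much target is there at the end, in percent of the starting material charged: Thursday's
- how much target is there at the end, in percent of the starting material charged: Tuesday's
- how much target is there at the end, in percent of the starting material charged: Saturday's

Beside Tuesday's stands a neighbour that looks nearly the same: the same flask, stopped at 2.5 h. We solve both ends and join them to see where each lands.

At the early end, material reaches the products after an average entry time 2.02 h. At the late end, the target and the isomer of the product B form a pair whose target share tends to f = 25.6%, and the excess over f dies away as exp(−λt), with λ = 0.188 h⁻¹, the forward and back rate constants of that step added. A pair starting as pure target comes level after 5.93 h. Joining the ends gives the crossing time tc, the entry time plus this levelling time, at which target and isomer of the product B stand equal: 7.94 h. This is kinetic against thermodynamic control within the pair.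

So the neighbour, read earlier than tc, should end with the target ahead, and Tuesday's, read later, with the isomer of the product B ahead. Saturday's, at 20 h, lies further past tc, while Thursday's, at 5.0 h, falls short of it.

For amounts, Thursday's we reckon as made and lost, each first order, which gives 44.1% target. For the later flasks we count the dormant form as giving back, since its relaxation half-life of 2.48 h is shorter than Tuesday's time. The pair then collects g = 90.7% of the charge, and the target is g times its share, with the clock started after the entry time: 38.3% on Tuesday's and 25.5% on Saturday's.

The forecast names the same leaders, target, isomer of the product B and isomer of the product B, and says that the target “bleeds into isomer B, which overtakes it”, but its target figures of 47%, 36% and 24% are not the same as ours.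

The simulation gives 46.5%, 36.2% and 25.8% target, and the leaders are target on Thursday's, isomer of the product B on Tuesday's and isomer of the product B on Saturday's. The lead changes hands between Thursday's 46.5% against 23.9% and Tuesday's 36.2% against 44.4%, on either side of tc = 7.94 h. In Tuesday's flask the target is made 3.62 times faster than it is used up at 1.53 h, each step taken net, but by the asked time that ratio has dropped to 0.364. The neighbour, stopped before tc, holds most as target, with 44.1% against 9.58% of the isomer of the product B.

The numbers come from no measurement; what happens was integrated by code.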